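The central quinone ring (C1 indole A, C2 OH, C3 C=O, C4 indole B, C5 prenyl, C6 C=O) is disconnected at C2–C3, C1–C6 and C5–C6. Its para oxygens on C3 and C6 are the signature of a chromium carbene benzannulation: the carbene carbon of an alkenyl(methoxy)carbene complex becomes C3, one CO ligand becomes C6, and a terminal 3-ethynylindole supplies C1 and C2. One operation thus builds the fully substituted ring as a 4-methoxyphenol with both indoles and the prenyl chain in place. The precursor is a pentacarbonylchromium carbene carrying C4 (N-silylated indole B) and C5 (a CH bearing the prenyl CH2); C2–H is hydroxylated afterwards.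

Key step: step 9

Assumption: 2, 11 and 16 are taken as purchasable; epoxide 22 is formed as a racemate whose two stereocentres vanish in step 12, so the route needs no stereocontrol (the target has no stereocentre).

Step 1
Reactants: 1 indole; 2 5-methylhex-4-enoic acid
Product: 4 1-(1H-indol-3-yl)-5-methylhex-4-en-1-one, via 5-methylhex-4-enoyl chloride 3 (not isolated)
Conditions: 2, (COCl)2, cat. DMF, CH2Cl2, 0 °C to rt, evaporate; 1, Et2AlCl, CH2Cl2, 0 °C, then 3
Reagents that add atoms: none
Why: Friedel–Crafts acylation at C3 of the unprotected indole, in which Et2AlCl activates the acid chloride and consumes the HCl, so no N-protection is needed and the trisubstituted alkene is not hydrochlorinated.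

Step 2
Reactants: 4 1-(1H-indol-3-yl)-5-methylhex-4-en-1-one
Product: 5 5-methyl-1-[1-(triisopropylsilyl)-1H-indol-3-yl]hex-4-en-1-one
Conditions: NaH, THF, 0 °C; i-Pr3SiCl, 0 °C to rt
Reagents that add atoms: triisopropylsilyl chloride, CC(C)[Si](Cl)(C(C)C)C(C)C
Why: N-silylation of the sodium indolide (the vinylogous-amide N–H is far more acidic than the ketone α-CH2); the bulky silyl group later shields N and C2 from the organolithium chemistry.

Step 3
Reactants: 5 5-methyl-1-[1-(triisopropylsilyl)-1H-indol-3-yl]hex-4-en-1-one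
Product: 6 N'-{(1E)-5-methyl-1-[1-(triisopropylsilyl)-1H-indol-3-yl]hex-4-en-1-ylidene}-2,4,6-triisopropylbenzenesulfonohydrazide
Conditions: 2,4,6-(i-Pr)3C6H2SO2NHNH2, cat. HCl, MeCN–THF, rt
Reagents that add atoms: 2,4,6-triisopropylbenzenesulfonohydrazide, CC(C)c1cc(C(C)C)c(S(=O)(=O)NN)c(C(C)C)c1
Why: Acid-catalysed condensation of a ketone with an arenesulfonyl hydrazide to the hydrazone, in which the sulfonamide nitrogen should settle anti to the bulky indolyl group and therefore syn to the α-CH2 that must be deprotonated next.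

Step 4
Reactants: 6 the trisylhydrazone; 7 hexacarbonylchromium, Cr(CO)6
Product: 10 pentacarbonyl{(E)-1-methoxy-6-methyl-2-[1-(triisopropylsilyl)indol-3-yl]hepta-2,5-dien-1-ylidene}chromium, via vinyllithium 8 (not isolated), via lithium acylchromate 9 (not isolated)
Conditions: n-BuLi (2.1 equiv), THF, −78 to 0 °C; Cr(CO)6, THF, 0 °C to rt; evaporate; Me3OBF4, CH2Cl2–H2O, 0 °C
Reagents that add atoms: trimethyloxonium tetrafluoroborate, C[O+](C)C.F[B-](F)(F)F
Why: Shapiro reaction (syn α-deprotonation of the hydrazone monoanion, then loss of sulfinate and N2) gives the vinyllithium with lithium trans to the side-chain CH2, and its addition to a CO ligand of Cr(CO)6 followed by O-methylation of the acylchromate is the classical Fischer carbene synthesis.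

Step 5
Reactants: 11 2,2-dimethylbut-3-enoic acid; 12 2-methylaniline
Product: 14 2,2-dimethyl-N-(2-methylphenyl)but-3-enamide, via 2,2-dimethylbut-3-enoyl chloride 13 (not isolated)
Conditions: 11, (COCl)2, cat. DMF, CH2Cl2, 0 °C to rt; then 12, Et3N, CH2Cl2, 0 °C to rt
Reagents that add atoms: none
Why: N-acylation of the aniline by the acid chloride; the quaternary α-carbon excludes enolisation or ketene formation.

Step 6
Reactants: 14 2,2-dimethyl-N-(2-methylphenyl)but-3-enamide
Product: 15 2-(2-methylbut-3-en-2-yl)-1H-indole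
Conditions: n-BuLi (3 equiv), THF, −20 °C to rt; H2O
Reagents that add atoms: none
Why: Madelung indole synthesis in its organolithium form, in which the N,C-dilithiated o-toluidide attacks its own amide carbonyl and dehydrates; an anilide without α-hydrogens is the best substrate class for it.

Step 7
Reactants: 15 2-(2-methylbut-3-en-2-yl)-1H-indole; 16 1-[(triisopropylsilyl)ethynyl]-1,2-benziodoxol-3(1H)-one
Product: 17 2-(2-methylbut-3-en-2-yl)-3-[(triisopropylsilyl)ethynyl]-1H-indole
Conditions: AuCl (5 mol %), Et2O, rt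
Reagents that add atoms: none
Why: Gold-catalysed electrophilic C3–H alkynylation of a free (NH) indole with an ethynylbenziodoxolone; C3 is the only nucleophilic position left, the linear alkyne tolerates the neighbouring quaternary carbon, and no N-protection or aldehyde homologation is needed.

Step 8
Reactants: 17 2-(2-methylbut-3-en-2-yl)-3-[(triisopropylsilyl)ethynyl]-1H-indole
Product: 18 3-ethynyl-2-(2-methylbut-3-en-2-yl)-1H-indole
Conditions: Bu4NF, THF, 0 °C
Reagents that add atoms: none
Why: Fluoride-induced protodesilylation of the alkynylsilane; the terminal alkyne is made last and used at once, because 3-ethynylindoles with a free N–H keep poorly.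

Step 9
Reactants: 10 the carbene complex; 18 3-ethynyl-2-(2-methylbut-3-en-2-yl)-1H-indole (1.5 equiv)
Product: 20 4-methoxy-2-[2-(2-methylbut-3-en-2-yl)-1H-indol-3-yl]-6-(3-methylbut-2-enyl)-5-[1-(triisopropylsilyl)indol-3-yl]phenol, via chromium-bound phenol 19 (not isolated)
Conditions: THF (0.05 M, degassed), 50 °C, Ar; then air, Et2O, rt
Reagents that add atoms: none
Why: Thermal loss of one CO from 10 lets the terminal alkyne of 18 insert into the Cr=C bond to give an η3-vinylcarbene, CO insertion turns this into a chromium-bound dienylketene, and the ketene carbon (C6) then bonds to the alkene carbon C5. This is the Dötz benzannulation of an alkenyl(alkoxy)carbene chromium complex with a terminal alkyne, the substrate class for which phenol formation is most dependable. The six-membered ring closes by a thermal 6π-electrocyclisation of the dienylketene (C5–C6 bond), and the resulting cyclohexadienone, which has H on C5, tautomerises to the phenol held on Cr(CO)3 until air releases it. No stereocentre is formed. The step needs regiocontrol (indole A next to the CO-derived C6, H next to the carbene-derived C3), and this follows from the steric preference of a terminal alkyne, whose bulky substituent settles away from the methoxy-bearing carbene carbon. It also needs CO insertion to win over five-ring formation, which an alkenyl complex in THF favours, and the E alkene of 10 keeps the side-chain CH2 outside the closing termini, although either geometry would lead to the same arene.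

Step 10
Reactants: 20 the 4-methoxyphenol
Product: 21 5-[2-(2-methylbut-3-en-2-yl)-1H-indol-3-yl]-3-(3-methylbut-2-en-1-yl)-2-[1-(triisopropylsilyl)-1H-indol-3-yl]cyclohexa-2,5-diene-1,4-dione
Conditions: PhI(OAc)2 (1.05 equiv), MeCN–H2O, 0 °C
Reagents that add atoms: water, O
Why: Oxidative demethylation of a 4-methoxyphenol by a hypervalent iodine reagent (ligand exchange at iodine with the phenol, attack of water at the methoxy-bearing para carbon C3, loss of methanol), which should be faster than oxidation of either indole.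

Step 11
Reactants: 21 the quinone
Product: 22 rac-1-[2-(2-methylbut-3-en-2-yl)-1H-indol-3-yl]-3-(3-methylbut-2-en-1-yl)-4-[1-(triisopropylsilyl)-1H-indol-3-yl]-7-oxabicyclo[4.1.0]hept-3-ene-2,5-dione (cis-fused oxirane on quinone C1–C2; enantiomer drawn: indole-bearing carbon S, CH carbon R)
Conditions: 30% aq. H2O2, Na2CO3, THF–H2O, 0 °C, short reaction time
Reagents that add atoms: hydrogen peroxide, OO
Why: Weitz–Scheffer nucleophilic epoxidation, in which hydroperoxide adds to C2, the only unsubstituted enone β-carbon, and the enolate closes the oxirane on the same face, so the two new stereocentres (C1, C2) are necessarily cis and racemic and are erased in step 12.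

Step 12
Reactants: 22 the quinone epoxide
Product: 24 2-hydroxy-6-(1H-indol-3-yl)-3-[2-(2-methylbut-3-en-2-yl)-1H-indol-3-yl]-5-(3-methylbut-2-en-1-yl)cyclohexa-2,5-diene-1,4-dione (CNP0134649.0), via N-silyl hydroxyquinone 23 (not isolated)
Conditions: camphorsulfonic acid (0.3 equiv), THF, rt; then Bu4NF (3 equiv), 0 °C to rt; dilute HCl wash
Reagents that add atoms: none
Why: Acid-catalysed isomerisation of a quinone epoxide to a hydroxyquinone (oxirane opening at C1, where the indol-3-yl group stabilises the cation, then loss of the C2 proton to the enol) under acid far too weak to cyclise the prenyl group, followed in the same flask by fluoride cleavage of the N–Si bond.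

Compound list
1 | 1H-indole | c1ccc2[nH]ccc2c1 | starting material
2 | 5-methylhex-4-enoic acid | CC(C)=CCCC(=O)O | starting material
3 | 5-methylhex-4-enoyl chloride | CC(C)=CCCC(=O)Cl | intermediate (not isolated)
4 | 1-(1H-indol-3-yl)-5-methylhex-4-en-1-one | CC(C)=CCCC(=O)c1c[nH]c2ccccc12 | intermediate
5 | 5-methyl-1-[1-(triisopropylsilyl)-1H-indol-3-yl]hex-4-en-1-one | CC(C)=CCCC(=O)c1cn([Si](C(C)C)(C(C)C)C(C)C)c2ccccc12 | intermediate
6 | N'-{(1E)-5-methyl-1-[1-(triisopropylsilyl)-1H-indol-3-yl]hex-4-en-1-ylidene}-2,4,6-triisopropylbenzenesulfonohydrazide | CC(C)=CCC/C(c1cn([Si](C(C)C)(C(C)C)C(C)C)c2ccccc12)=N\NS(=O)(=O)c1c(C(C)C)cc(C(C)C)cc1C(C)C | intermediate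
7 | hexacarbonylchromium, Cr(CO)6 | O=C=[Cr](=C=O)(=C=O)(=C=O)(=C=O)=C=O | starting material
8 | {(1Z)-5-methyl-1-[1-(triisopropylsilyl)-1H-indol-3-yl]hexa-1,4-dien-1-yl}lithium (Li trans to the CH2) | [Li]/C(c1cn([Si](C(C)C)(C(C)C)C(C)C)c2ccccc12)=C/CC=C(C)C | intermediate (not isolated)
9 | lithium pentacarbonyl{(2E)-6-methyl-2-[1-(triisopropylsilyl)-1H-indol-3-yl]hepta-2,5-dienoyl}chromate | [Li+].[O-]C(=[Cr](=C=O)(=C=O)(=C=O)(=C=O)=C=O)/C(c1cn([Si](C(C)C)(C(C)C)C(C)C)c2ccccc12)=C/CC=C(C)C | intermediate (not isolated)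
10 | pentacarbonyl{(E)-1-methoxy-6-methyl-2-[1-(triisopropylsilyl)indol-3-yl]hepta-2,5-dien-1-ylidene}chromium | COC(=[Cr](=C=O)(=C=O)(=C=O)(=C=O)=C=O)/C(c1cn([Si](C(C)C)(C(C)C)C(C)C)c2ccccc12)=C/CC=C(C)C | intermediate (key-step precursor)
11 | 2,2-dimethylbut-3-enoic acid | C=CC(C)(C)C(=O)O | starting material
12 | 2-methylaniline | Cc1ccccc1N | starting material
13 | 2,2-dimethylbut-3-enoyl chloride | C=CC(C)(C)C(=O)Cl | intermediate (not isolated)
14 | 2,2-dimethyl-N-(2-methylphenyl)but-3-enamide | C=CC(C)(C)C(=O)Nc1ccccc1C | intermediate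
15 | 2-(2-methylbut-3-en-2-yl)-1H-indole | C=CC(C)(C)c1cc2ccccc2[nH]1 | intermediate
16 | 1-[(triisopropylsilyl)ethynyl]-1,2-benziodoxol-3(1H)-one | CC(C)[Si](C#CI1OC(=O)c2ccccc12)(C(C)C)C(C)C | starting material
17 | 2-(2-methylbut-3-en-2-yl)-3-[(triisopropylsilyl)ethynyl]-1H-indole | C=CC(C)(C)c1[nH]c2ccccc2c1C#C[Si](C(C)C)(C(C)C)C(C)C | intermediate
18 | 3-ethynyl-2-(2-methylbut-3-en-2-yl)-1H-indole | C#Cc1c(C(C)(C)C=C)[nH]c2ccccc12 | intermediate (key-step precursor)
19 | tricarbonylchromium complex of phenol 20 (Cr(CO)3 η6-bound to the new ring; written as two parts) | COc1cc(-c2c(C(C)(C)C=C)[nH]c3ccccc23)c(O)c(CC=C(C)C)c1-c1cn([Si](C(C)C)(C(C)C)C(C)C)c2ccccc12.O=C=[Cr](=C=O)=C=O | intermediate (not isolated)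
20 | 4-methoxy-2-[2-(2-methylbut-3-en-2-yl)-1H-indol-3-yl]-6-(3-methylbut-2-enyl)-5-[1-(triisopropylsilyl)indol-3-yl]phenol | COc1cc(-c2c(C(C)(C)C=C)[nH]c3ccccc23)c(O)c(CC=C(C)C)c1-c1cn([Si](C(C)C)(C(C)C)C(C)C)c2ccccc12 | intermediate (key-step product)
21 | 5-[2-(2-methylbut-3-en-2-yl)-1H-indol-3-yl]-3-(3-methylbut-2-en-1-yl)-2-[1-(triisopropylsilyl)-1H-indol-3-yl]cyclohexa-2,5-diene-1,4-dione | O=C1C=C(c2c(C(C)(C)C=C)[nH]c3ccccc23)C(=O)C(CC=C(C)C)=C1c1cn([Si](C(C)C)(C(C)C)C(C)C)c2ccccc12 | intermediate
22 | rac-(1S,6R)-1-[2-(2-methylbut-3-en-2-yl)-1H-indol-3-yl]-3-(3-methylbut-2-en-1-yl)-4-[1-(triisopropylsilyl)-1H-indol-3-yl]-7-oxabicyclo[4.1.0]hept-3-ene-2,5-dione (racemate, one enantiomer drawn) | O=C1[C@@H]2O[C@]2(c3c(C(C)(C)C=C)[nH]c4ccccc34)C(=O)C(CC=C(C)C)=C1c5cn([Si](C(C)C)(C(C)C)C(C)C)c6ccccc56 | intermediate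
23 | 2-hydroxy-3-[2-(2-methylbut-3-en-2-yl)-1H-indol-3-yl]-5-(3-methylbut-2-en-1-yl)-6-[1-(triisopropylsilyl)-1H-indol-3-yl]cyclohexa-2,5-diene-1,4-dione | C=CC(C)(C)c1[nH]c2ccccc2c1C1=C(O)C(=O)C(c2cn([Si](C(C)C)(C(C)C)C(C)C)c3ccccc23)=C(CC=C(C)C)C1=O | intermediate (not isolated)
24 | 2-hydroxy-6-(1H-indol-3-yl)-3-[2-(2-methylbut-3-en-2-yl)-1H-indol-3-yl]-5-(3-methylbut-2-en-1-yl)cyclohexa-2,5-diene-1,4-dione | C=CC(C)(C)c1[nH]c2ccccc2c1C1=C(O)C(=O)C(c2c[nH]c3ccccc23)=C(CC=C(C)C)C1=O | target

Total step count: 12. Longest linear sequence: 8 steps (steps 1–4 or 5–8, then 9–12).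

Steps most likely to fail

Step 9. The alkyne insertion may be too slow for the crowded, electron-rich ethynylindole. In that case 18 would oligomerise and 10 would decay (loss of chromium, migration of the skipped diene) before the ring is built, or CO insertion might be bypassed. The fallback sets out from 10 and 15 and comes back at 20. The benzannulation is run under the conditions of step 9 with the small, purchasable alkyne 2-ethynyl-4,4,5,5-tetramethyl-1,3,2-dioxaborolane. Its boron-bearing carbon should again settle next to the phenol carbon, giving, through the chromium-bound boronate phenol F1, the boronate phenol F2. Indole 15 is brominated at C3 (NBS, THF, −78 to 0 °C) to the 3-bromoindole F3. A Suzuki–Miyaura coupling of F2 with F3 (Pd(OAc)2, SPhos, K3PO4, dioxane–H2O, 80 °C) then forms the C1–indole A bond and delivers 20. The ring is still assembled by the same three-component union, but the hindered biaryl bond is no longer asked of the insertion step.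

Step 4. The second deprotonation of the hydrazone may stay incomplete. The vinyllithium may also be quenched by the doubly allylic CH2 of a neighbouring molecule during the warm-up needed for nitrogen loss, or be captured poorly by the sparingly soluble Cr(CO)6. The slow condensation of step 3 on a vinylogous-amide ketone belongs to the same weak spot. The fallback sets out from 5 and comes back at 19. Ketone 5 is converted into the enol triflate F4 (KN(SiMe3)2, PhNTf2, THF, −78 °C). Palladium-catalysed stannylation (Me3SnSnMe3, Pd(PPh3)4, LiCl, THF, 60 °C) gives the vinylstannane F5. Tin–lithium exchange (MeLi, THF, −78 °C) gives the vinyllithium F6 at low temperature, free of sulfinate and without a warm-up. Cr(CO)6 and then Me3OBF4 convert it, through the acylchromate F7, into the carbene complex F8, the geometric isomer of 10. F8 and 18 under the conditions of step 9 should converge on 19 and hence 20, because the alkene geometry is lost when C5 becomes an arene carbon.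

Step 11. Over-oxidation may occur: the oxirane may open prematurely in base, and hydroperoxide may then cleave the hydroxyquinone ring. Hydroperoxide may also attack the indoles or the fully substituted C5. The fallback sets out from 21 and comes back at 23. Oxidative amination of the quinone C2–H with morpholine (Cu(OAc)2 cat., air, MeOH, rt) gives the morpholinoquinone F9. Hydrolysis of this vinylogous amide (aq. NaOH, MeOH–THF, 50 °C, then acidification) gives 23, which is desilylated with Bu4NF as in step 12.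

Further compounds
F1 | step 9 | tricarbonylchromium complex of boronate phenol F2 (Cr(CO)3 η6-bound; written as two parts) | COc1cc(B2OC(C)(C)C(C)(C)O2)c(O)c(CC=C(C)C)c1-c1cn([Si](C(C)C)(C(C)C)C(C)C)c2ccccc12.O=C=[Cr](=C=O)=C=O
F2 | step 9 | 4-methoxy-6-(3-methylbut-2-en-1-yl)-2-(4,4,5,5-tetramethyl-1,3,2-dioxaborolan-2-yl)-5-[1-(triisopropylsilyl)-1H-indol-3-yl]phenol | COc1cc(B2OC(C)(C)C(C)(C)O2)c(O)c(CC=C(C)C)c1-c1cn([Si](C(C)C)(C(C)C)C(C)C)c2ccccc12
F3 | step 9 | 3-bromo-2-(2-methylbut-3-en-2-yl)-1H-indole | C=CC(C)(C)c1[nH]c2ccccc2c1Br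
F4 | step 4 | (1Z)-5-methyl-1-[1-(triisopropylsilyl)-1H-indol-3-yl]hexa-1,4-dien-1-yl trifluoromethanesulfonate | FC(F)(F)S(=O)(=O)O/C(c1cn([Si](C(C)C)(C(C)C)C(C)C)c2ccccc12)=C\CC=C(C)C
F5 | step 4 | trimethyl{(1Z)-5-methyl-1-[1-(triisopropylsilyl)-1H-indol-3-yl]hexa-1,4-dien-1-yl}stannane | C[Sn](C)(C)/C(c1cn([Si](C(C)C)(C(C)C)C(C)C)c2ccccc12)=C\CC=C(C)C
F6 | step 4 | {(1E)-5-methyl-1-[1-(triisopropylsilyl)-1H-indol-3-yl]hexa-1,4-dien-1-yl}lithium (Li cis to the CH2) | [Li]/C(c1cn([Si](C(C)C)(C(C)C)C(C)C)c2ccccc12)=C\CC=C(C)C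
F7 | step 4 | lithium pentacarbonyl{(2Z)-6-methyl-2-[1-(triisopropylsilyl)-1H-indol-3-yl]hepta-2,5-dienoyl}chromate | [Li+].[O-]C(=[Cr](=C=O)(=C=O)(=C=O)(=C=O)=C=O)/C(c1cn([Si](C(C)C)(C(C)C)C(C)C)c2ccccc12)=C\CC=C(C)C
F8 | step 4 | pentacarbonyl{(Z)-1-methoxy-6-methyl-2-[1-(triisopropylsilyl)indol-3-yl]hepta-2,5-dien-1-ylidene}chromium | COC(=[Cr](=C=O)(=C=O)(=C=O)(=C=O)=C=O)/C(c1cn([Si](C(C)C)(C(C)C)C(C)C)c2ccccc12)=C\CC=C(C)C
F9 | step 11 | 3-[2-(2-methylbut-3-en-2-yl)-1H-indol-3-yl]-5-(3-methylbut-2-en-1-yl)-2-(morpholin-4-yl)-6-[1-(triisopropylsilyl)-1H-indol-3-yl]cyclohexa-2,5-diene-1,4-dione | O=C1C(N2CCOCC2)=C(c3c(C(C)(C)C=C)[nH]c4ccccc34)C(=O)C(CC=C(C)C)=C1c5cn([Si](C(C)C)(C(C)C)C(C)C)c6ccccc56
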